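With little material to spare, I decided to reckon how much transfer agent the flask could bear before I charged any of it.

| flask | solid substrate | partner | transfer agent | initiator | time |
|---|---|---|---|---|---|
| alpha | 0.0050 M | 5.25 mM | 0.400 mM | 0.12 mM | 50 s |
| gamma | 0.0050 M | 5.25 mM | 0.800 mM | 0.12 mM | 50 s |
| epsilon | 0.0050 M | 5.25 mM | 1.50 mM | 0.12 mM | 50 s |

    2 partner → self-condensation product (k1 = 7.2 L mol⁻¹ s⁻¹)
    partner + first chain carrier → target + second chain carrier (k2 = 9.0 × 10⁵ L mol⁻¹ s⁻¹)
    starting material + initiating radical → capped initiator + first chain carrier (k3 = 1.8 × 10⁷ L mol⁻¹ s⁻¹)
    initiator → 2 initiating radical (k4 = 0.016 s⁻¹)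
    starting material + second chain carrier → released group + first chain carrier (k5 = 4.0 × 10⁵ L mol⁻¹ s⁻¹)
    solid substrate ⇌ starting material, rate k6*(cs6 - [starting material]) while solid is left; crystals form when [starting material] > cs6 (cs6 = 2.2 mM, k6 = 0.085 s⁻¹)
    2 idle radical → ended radicals (k7 = 4.8 × 10⁸ L mol⁻¹ s⁻¹)
    transfer agent + first chain carrier → side product + idle radical (k8 = 64000 L mol⁻¹ s⁻¹)
    2 first chain carrier → ended chains (k9 = 1.5 × 10⁷ L mol⁻¹ s⁻¹)

- percent here means solid substrate units held: one ended chains counts as two
- for a step with 2 of a species take k times the square, and two of it per event
- solid substrate is a solid; its amount is given per volume of the solution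
- at the start none of the solid substrate is in solution
- "hardly changes" means that all values lie within two and a half points (for a concentration: within two and a half percent of the largest)
- run time (alpha): 50 s

- [target] at the end for alpha, gamma, epsilon, in this order
- the shape of the row from first to last (falls all the way / rises all the way / rises, then falls / falls, then rises / hardly changes)

**Two drains.** Alpha and gamma look nearly the same, for they differ in transfer agent, 0.400 mM against 0.800 mM. In both flasks partner leaves by the chain and by self-condensation. I replaced the partner curve by a straight fall from the charge to nothing. The mean of its square is then a third of the charge squared, and the mean self-condensation loss came to 0.132 mM s⁻¹.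

**Chain speed.** Dissolution delivers at most 0.187 mM s⁻¹, reached while starting material stands near nothing. Initiator supplied first chain carrier at a mean of 0.00264 mM s⁻¹ over 50 s. I let transfer end each carrier and took partner at half its charge. The chain then multiplies that supply by the ratio of the rates at which a carrier meets partner and transfer agent. That gave 0.244 mM s⁻¹ in alpha and 0.122 mM s⁻¹ in gamma.

**Chain share.** I took the slower of chain speed and dissolution and divided it by itself plus the loss. For alpha this gave 58.6% and for gamma 48.0%. This fraction of the partner charge expected as target is what I called the chain share. Alpha stands above gamma because the slower speed in alpha, that of dissolution, is faster than the chain speed in gamma. I expected alpha's partner curve to sag below the straight line, because self-condensation at the charge runs at 0.397 mM s⁻¹, faster than its mean, so I expected my share for alpha to run low.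

**The forecast.** The forecast gave 0.0034 M, 0.0029 M and 0.0022 M, a row that falls all the way. Its ground was this: “makes the chain radical-limited, so more partner is lost to self-condensation and the target falls steadily across the row”. For alpha its value is 64.8% of the partner charge, higher than my share.

**The flasks.** The flasks ended at 0.00339 M, 0.00300 M and 0.00217 M of target, a row that falls all the way. At 13.7 s, alpha made starting material 1.03 times as fast as it used it up, each step taken net. Alpha turned 64.6% of its partner charge into target, against a chain share of 58.6%. Epsilon, with 1.50 mM of transfer agent, has a chain speed of 0.0650 mM s⁻¹ and a chain share of 33.0%, and it ended with 41.3% of its partner charge as target.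

The constants used here are made up; what happens was integrated by code.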